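## Retrosynthetic overview

1. Kanzonol X ⇐ its 2',4'-bis(MOM) ether; only MOM removal follows the ring construction.
2. Rings C and A ⇐ formed together in one operation from an acyclic (R)-α-diazo vinyl ketone carrying a tethered prenyl alkynyl ether: Wolff rearrangement → vinylketene → intramolecular [2+2] with the ynol ether (closes ring C) → 4π opening, 6π closure, tautomerisation (closes ring A and places 7-OH, 8-prenyl and O1).
3. Diazo ketone ⇐ vinyl ketone (diazo transfer) ⇐ aldehyde + vinyl Grignard; alkynyl ether ⇐ primary alcohol + trichloroethylene, then alkynyllithium + prenyl bromide.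
4. C3 stereocentre ⇐ catalytic enantioselective hydroboration of a 1,1-disubstituted aryl alkene (aryl ketone + Wittig).
5. Ring B is bought (resorcinol bis-MOM ether) and dressed by two directed ortho-lithiations; ring order: B (bought), then C and A simultaneously.

Assumption and notation: 1,3-bis(methoxymethoxy)benzene is bought as such; the enantiomer of the hydroboration ligand is chosen by its sense of induction so that C3 is (R); Ar = 2,4-bis(methoxymethoxy)-3-(3-methylbut-2-en-1-yl)phenyl, prenyl = 3-methylbut-2-en-1-yl.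

## Route

Step 1
Reactants: 1 1,3-bis(methoxymethoxy)benzene; 2 1-bromo-3-methylbut-2-ene (prenyl bromide)
Product: 4 1,3-bis(methoxymethoxy)-2-(3-methylbut-2-en-1-yl)benzene, via aryllithium 3 (not isolated)
Conditions: n-BuLi, TMEDA, THF, 0 °C; CuI (5 mol%), 2, −78 °C → rt
Reagents that add atoms: none
Why: The two OMOM groups direct lithiation to the carbon between them (directed ortho-metalation), and the copper-assisted SN2 allylation with the primary allylic bromide gives the linear prenyl arene.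

Step 2
Reactants: 4 1,3-bis(methoxymethoxy)-2-(3-methylbut-2-en-1-yl)benzene; 5 4,4-dimethoxybutanenitrile
Product: 8 1-Ar-4,4-dimethoxybutan-1-one, via aryllithium 6 (not isolated), via N-lithio ketimine 7 (not isolated)
Conditions: s-BuLi, TMEDA, THF, −78 °C; 5, −78 → 0 °C; then H2O, SiO2, rt
Reagents that add atoms: water (O)
Why: With C2 blocked, a second directed ortho-metalation occurs next to one OMOM group; the aryllithium adds once to the nitrile (the N-lithio ketimine cannot add again) and neutral hydrolysis gives the ketone without touching the acetal or the MOM ethers.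

Step 3
Reactants: 8 1-Ar-4,4-dimethoxybutan-1-one; 9 methyltriphenylphosphonium bromide
Product: 10 2-Ar-5,5-dimethoxypent-1-ene
Conditions: KOt-Bu, THF, 0 °C → rt
Reagents that add atoms: none
Why: Wittig methylenation of the aryl alkyl ketone with the non-stabilised ylide; acetal, MOM ethers and the prenyl alkene are inert.

Step 4
Reactants: 10 2-Ar-5,5-dimethoxypent-1-ene
Product: 12 (2R)-2-Ar-5,5-dimethoxypentan-1-ol, via pinacol boronate 11 (not isolated)
Conditions: (IPO)CoCl2 (IPO = chiral iminopyridine-oxazoline ligand, 2 mol%), NaBHEt3 (6 mol%), HBpin, THF, rt; then NaOH, H2O2, 0 °C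
Reagents that add atoms: hydrogen peroxide (OO)
Why: Cobalt-hydride catalysed enantioselective anti-Markovnikov hydroboration of a 1,1-disubstituted aryl alkene (the trisubstituted prenyl alkene does not insert) delivers hydrogen to one face of the benzylic carbon, setting C3 as (R), and stereoretentive C–B oxidation gives the primary alcohol.

Step 5
Reactants: 12 (2R)-2-Ar-5,5-dimethoxypentan-1-ol; 13 trichloroethylene
Product: 15 (4R)-4-Ar-5-[(E)-1,2-dichloroethenoxy]pentanal, via dichlorovinyl ether acetal 14 (not isolated)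
Conditions: KH, THF, 0 °C; 13, −40 °C → rt; then 1 M HCl, THF–H2O, rt
Reagents that add atoms: water (O)
Why: Greene dichlorovinyl ether synthesis (the potassium alkoxide adds anti to dichloroacetylene generated in the flask), after which the chlorine-deactivated enol ether and the aryl MOM ethers survive the mild acid that hydrolyses the dimethyl acetal.

Step 6
Reactants: 15 (4R)-4-Ar-5-[(E)-1,2-dichloroethenoxy]pentanal; 16 vinylmagnesium bromide; 2 1-bromo-3-methylbut-2-ene
Product: 19 (3RS,6R)-6-Ar-7-[(5-methylhex-4-en-1-yn-1-yl)oxy]hept-1-en-3-ol, via bromomagnesium alkoxide 17 (not isolated), via lithium alkoxyacetylide 18 (not isolated)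
Conditions: CH2=CHMgBr (1.1 equiv), THF, −78 °C; n-BuLi (3.3 equiv), −78 → −40 °C; CuI (10 mol%), 2, −40 → 0 °C; then H2O
Reagents that add atoms: none
Why: Grignard 1,2-addition gives an alkoxide that is inert while excess n-BuLi converts the dichlorovinyl ether into the lithium alkoxyacetylide (dehydrochlorination, then chlorine–lithium exchange), whose copper-catalysed SN2 allylation gives the ynol ether; the new carbinol centre is formed unselectively and is erased in step 7.

Step 7
Reactants: 19 (3RS,6R)-6-Ar-7-[(5-methylhex-4-en-1-yn-1-yl)oxy]hept-1-en-3-ol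
Product: 20 (6R)-6-Ar-7-[(5-methylhex-4-en-1-yn-1-yl)oxy]hept-1-en-3-one
Conditions: MnO2 (activated, excess), CH2Cl2, rt
Reagents that add atoms: none
Why: MnO2 oxidises only the allylic alcohol under neutral heterogeneous conditions, leaving the acid-labile ynol ether, the MOM ethers and the prenyl groups intact.

Step 8
Reactants: 20 (6R)-6-Ar-7-[(5-methylhex-4-en-1-yn-1-yl)oxy]hept-1-en-3-one
Product: 22 (6R)-6-Ar-4-diazo-7-[(5-methylhex-4-en-1-yn-1-yl)oxy]hept-1-en-3-one, via lithium trifluoroacetyl enolate 21 (not isolated)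
Conditions: LiN(SiMe3)2, THF, −78 °C; CF3CO2CH2CF3, −78 °C; then MsN3, Et3N, H2O, MeCN, rt
Reagents that add atoms: methanesulfonyl azide (CS(=O)(=O)N=[N+]=[N-])
Why: Detrifluoroacetylative diazo transfer (Regitz-type, Danheiser variant): C4 is the only enolisable position, kinetic enolisation and Claisen trifluoroacetylation activate it for transfer from MsN3 with loss of the trifluoroacetyl group, and no acid is used so the ynol ether survives.

Step 9
Reactants: 22 (6R)-6-Ar-4-diazo-7-[(5-methylhex-4-en-1-yn-1-yl)oxy]hept-1-en-3-one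
Product: 27 (3R)-3-Ar-8-prenyl-3,4-dihydro-2H-chromen-7-ol, via vinylketene 23 (not isolated), via cyclobutenone 24 (not isolated), via dienylketene 25 (not isolated), via cyclohexadienone 26 (not isolated)
Conditions: hν (365 nm), ClCH2CH2Cl (0.01 M), rt; then 80 °C
Reagents that add atoms: none
Why: Proposed new method: photochemical Wolff rearrangement (vinyl shift) gives vinylketene 23, whose carbonyl carbon is attacked by the nucleophilic prenyl-bearing carbon of the tethered ynol ether while the ketene α-carbon bonds to the oxygen-bearing alkyne carbon, so the [2+2] closes ring C as the fused 3-alkoxy-4-vinylcyclobutenone 24 at rt (before the alkynyl ether can fragment thermally); at 80 °C 24 opens (4π) to dienylketene 25, in which ring C holds the vinyl and ketenyl arms cis, and 6π closure to dienone 26 and tautomerisation give ring A with OH at C7, prenyl at C8 and the ring oxygen at C8a, C3 being a spectator; the closest known reactions are the intermolecular Danheiser benzannulation of α-diazo enones with alkynyl ethers and intramolecular ketene–alkyne [2+2] cycloadditions.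

Step 10
Reactants: 27 (3R)-3-Ar-8-prenyl-3,4-dihydro-2H-chromen-7-ol
Product: 28 kanzonol X
Conditions: HCl (3 M aq), MeOH, rt
Reagents that add atoms: none
Why: Acid-catalysed acetal exchange removes both MOM groups as dimethoxymethane under conditions mild enough that the ortho-prenyl phenols do not cyclise to dimethylchromans, and C3 is untouched.

## Compound list

1 | 1,3-bis(methoxymethoxy)benzene | COCOc1cccc(OCOC)c1 | starting material
2 | 1-bromo-3-methylbut-2-ene (prenyl bromide) | CC(C)=CCBr | starting material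
3 | [2,6-bis(methoxymethoxy)phenyl]lithium | [Li]c1c(OCOC)cccc1OCOC | intermediate
4 | 1,3-bis(methoxymethoxy)-2-(3-methylbut-2-en-1-yl)benzene | COCOc1cccc(OCOC)c1CC=C(C)C | intermediate
5 | 4,4-dimethoxybutanenitrile | COC(OC)CCC#N | starting material
6 | [2,4-bis(methoxymethoxy)-3-(3-methylbut-2-en-1-yl)phenyl]lithium (Ar–Li) | [Li]c1ccc(OCOC)c(CC=C(C)C)c1OCOC | intermediate
7 | N-lithio imine of 1-Ar-4,4-dimethoxybutan-1-one | [Li]N=C(CCC(OC)OC)c1ccc(OCOC)c(CC=C(C)C)c1OCOC | intermediate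
8 | 1-Ar-4,4-dimethoxybutan-1-one | COC(OC)CCC(=O)c1ccc(OCOC)c(CC=C(C)C)c1OCOC | intermediate
9 | methyltriphenylphosphonium bromide | C[P+](c1ccccc1)(c1ccccc1)c1ccccc1.[Br-] | starting material
10 | 2-Ar-5,5-dimethoxypent-1-ene | C=C(CCC(OC)OC)c1ccc(OCOC)c(CC=C(C)C)c1OCOC | intermediate
11 | 2-[(2R)-2-Ar-5,5-dimethoxypentyl]-4,4,5,5-tetramethyl-1,3,2-dioxaborolane | CC1(C)OB(C[C@@H](c2ccc(OCOC)c(CC=C(C)C)c2OCOC)CCC(OC)OC)OC1(C)C | intermediate
12 | (2R)-2-Ar-5,5-dimethoxypentan-1-ol | OC[C@@H](c1ccc(OCOC)c(CC=C(C)C)c1OCOC)CCC(OC)OC | intermediate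
13 | trichloroethylene | ClC=C(Cl)Cl | starting material
14 | (E)-1,2-dichloroethenyl (2R)-2-Ar-5,5-dimethoxypentyl ether | Cl/C=C(Cl)\OC[C@@H](c1ccc(OCOC)c(CC=C(C)C)c1OCOC)CCC(OC)OC | intermediate
15 | (4R)-4-Ar-5-[(E)-1,2-dichloroethenoxy]pentanal | Cl/C=C(Cl)\OC[C@@H](c1ccc(OCOC)c(CC=C(C)C)c1OCOC)CCC=O | intermediate
16 | vinylmagnesium bromide | C=C[Mg]Br | starting material
17 | bromomagnesium (3RS,6R)-6-Ar-7-[(E)-1,2-dichloroethenoxy]hept-1-en-3-olate | Cl/C=C(Cl)\OC[C@@H](c1ccc(OCOC)c(CC=C(C)C)c1OCOC)CCC(O[Mg]Br)C=C | intermediate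
18 | {[(2R,5RS)-2-Ar-5-(bromomagnesiooxy)hept-6-en-1-yl]oxy}ethynyllithium | [Li]C#COC[C@@H](c1ccc(OCOC)c(CC=C(C)C)c1OCOC)CCC(O[Mg]Br)C=C | intermediate
19 | (3RS,6R)-6-Ar-7-[(5-methylhex-4-en-1-yn-1-yl)oxy]hept-1-en-3-ol | CC(C)=CCC#COC[C@@H](c1ccc(OCOC)c(CC=C(C)C)c1OCOC)CCC(O)C=C | intermediate
20 | (6R)-6-Ar-7-[(5-methylhex-4-en-1-yn-1-yl)oxy]hept-1-en-3-one | CC(C)=CCC#COC[C@@H](c1ccc(OCOC)c(CC=C(C)C)c1OCOC)CCC(=O)C=C | intermediate
21 | lithium enolate of (6R)-6-Ar-7-[(5-methylhex-4-en-1-yn-1-yl)oxy]-4-(trifluoroacetyl)hept-1-en-3-one | [Li]OC(=C(C[C@H](c1ccc(OCOC)c(CC=C(C)C)c1OCOC)COC#CCC=C(C)C)C(=O)C=C)C(F)(F)F | intermediate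
22 | (6R)-6-Ar-4-diazo-7-[(5-methylhex-4-en-1-yn-1-yl)oxy]hept-1-en-3-one | C=CC(=O)C(=[N+]=[N-])C[C@H](c1ccc(OCOC)c(CC=C(C)C)c1OCOC)COC#CCC=C(C)C | intermediate
23 | (4R)-4-Ar-2-ethenyl-5-[(5-methylhex-4-en-1-yn-1-yl)oxy]pent-1-en-1-one (vinylketene) | C=CC(=C=O)C[C@H](c1ccc(OCOC)c(CC=C(C)C)c1OCOC)COC#CCC=C(C)C | intermediate
24 | (4R,6RS)-4-Ar-6-ethenyl-8-prenyl-2-oxabicyclo[4.2.0]oct-1(8)-en-7-one | C=CC12C[C@H](c3ccc(OCOC)c(CC=C(C)C)c3OCOC)COC1=C(CC=C(C)C)C2=O | intermediate
25 | 2-[(3R)-3-Ar-5-ethenyl-3,4-dihydro-2H-pyran-6-yl]-5-methylhexa-1,4-dien-1-one (dienylketene) | O=C=C(CC=C(C)C)C1=C(C=C)C[C@H](c2ccc(OCOC)c(CC=C(C)C)c2OCOC)CO1 | intermediate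
26 | (3R)-3-Ar-8-prenyl-3,4-dihydro-2H-chromen-7(6H)-one | O=C1CC=C2C[C@H](c3ccc(OCOC)c(CC=C(C)C)c3OCOC)COC2=C1CC=C(C)C | intermediate
27 | (3R)-3-[2,4-bis(methoxymethoxy)-3-(3-methylbut-2-en-1-yl)phenyl]-8-(3-methylbut-2-en-1-yl)-3,4-dihydro-2H-chromen-7-ol | CC(C)=CCc1c(OCOC)ccc([C@@H]2COc3c(ccc(O)c3CC=C(C)C)C2)c1OCOC | intermediate
28 | kanzonol X, 4-[(3R)-7-hydroxy-8-(3-methylbut-2-en-1-yl)-3,4-dihydro-2H-chromen-3-yl]-2-(3-methylbut-2-en-1-yl)benzene-1,3-diol | CC(C)=CCc1c(O)ccc([C@@H]2COc3c(ccc(O)c3CC=C(C)C)C2)c1O | target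

## Step count and risks

Total step count: 10. Longest linear sequence: 10 steps (1 → 28); 2, 5, 9, 13 and 16 are bought.

Steps most likely to fail:

Step 9 (ring-forming cascade). The acyl carbene may undergo a 1,2-hydrogen shift to a dienone instead of the Wolff shift, or the ketene may fail to reach the tethered alkyne. The fallback separates the two ring closures; it sets out from 12 and comes back at 27. Alcohol 12 is converted with TsCl and pyridine into the tosylate F1. Mild aqueous acid then frees the aldehyde F2. Addition of 16 gives the allylic alcohol F3, and MnO2 gives the vinyl ketone F4. Diazo transfer as in step 8 gives the diazo ketone F5. F5 is irradiated and then heated to 80 °C with the silyl ynol ether F6, which is made by Kowalski homologation of ethyl 4-methylpent-3-enoate and trapping of the lithium ynolate with TIPSOTf. This intermolecular Danheiser benzannulation gives the resorcinol monosilyl ether F7. Bu4NF then frees the phenoxide next to the side chain, which displaces the tosylate (6-exo) to close ring C and give 27.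

Step 8 (diazo transfer on an unsubstituted vinyl ketone). The enone 20 may oligomerise by Michael addition under LiN(SiMe3)2, and the diazo ketone may add to another enone. The fallback carries a traceless silyl group on the vinyl terminus; it sets out from 15 and comes back at 28. Aldehyde 15 is treated with (E)-Me3SiCH=CHMgBr in place of 16, then with n-BuLi, CuI and 2 as in step 6, to give the silylated allylic alcohol F8. MnO2 gives the β-silyl enone F9, which is robust to base and to dipolar addition. Diazo transfer gives the diazo ketone F10. Irradiation and heating as in step 9 give the 6-silyl chromanol F11. HCl in MeOH then removes both MOM groups and the aryl–silicon bond (ipso-protodesilylation ortho to the phenol) to give 28.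

Step 4 (enantioselective hydroboration). The ortho OMOM group twists the styrene and may lower rate and selectivity. The fallback sets the centre by dynamic kinetic resolution instead; it sets out from 10 and comes back at 12. Alkene 10 is hydroborated with 9-BBN and oxidised (NaOH, H2O2) to the racemic alcohol F12. Pyridine-buffered Dess–Martin oxidation gives the racemic α-aryl aldehyde F13. Hydrogenation with RuCl2[(S)-xylbinap][(S)-daipen] (or its antipode, whichever gives the R product), KOt-Bu and H2 in i-PrOH reduces one enantiomer faster while the aldehyde racemises through its enolate, giving (R)-12; the prenyl alkenes are not reduced by this carbonyl-selective catalyst.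

## Further compounds

F1 | step 9 | (2R)-2-Ar-5,5-dimethoxypentyl 4-methylbenzenesulfonate | Cc1ccc(cc1)S(=O)(=O)OC[C@@H](c1ccc(OCOC)c(CC=C(C)C)c1OCOC)CCC(OC)OC
F2 | step 9 | (2R)-2-Ar-5-oxopentyl 4-methylbenzenesulfonate | Cc1ccc(cc1)S(=O)(=O)OC[C@@H](c1ccc(OCOC)c(CC=C(C)C)c1OCOC)CCC=O
F3 | step 9 | (2R,5RS)-2-Ar-5-hydroxyhept-6-en-1-yl 4-methylbenzenesulfonate | Cc1ccc(cc1)S(=O)(=O)OC[C@@H](c1ccc(OCOC)c(CC=C(C)C)c1OCOC)CCC(O)C=C
F4 | step 9 | (2R)-2-Ar-5-oxohept-6-en-1-yl 4-methylbenzenesulfonate | Cc1ccc(cc1)S(=O)(=O)OC[C@@H](c1ccc(OCOC)c(CC=C(C)C)c1OCOC)CCC(=O)C=C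
F5 | step 9 | (2R)-2-Ar-4-diazo-5-oxohept-6-en-1-yl 4-methylbenzenesulfonate | Cc1ccc(cc1)S(=O)(=O)OC[C@@H](c1ccc(OCOC)c(CC=C(C)C)c1OCOC)CC(=[N+]=[N-])C(=O)C=C
F6 | step 9 | triisopropyl[(5-methylhex-4-en-1-yn-1-yl)oxy]silane | CC(C)=CCC#CO[Si](C(C)C)(C(C)C)C(C)C
F7 | step 9 | (2R)-2-Ar-3-{4-hydroxy-3-(3-methylbut-2-en-1-yl)-2-[(triisopropylsilyl)oxy]phenyl}propyl 4-methylbenzenesulfonate | Cc1ccc(cc1)S(=O)(=O)OC[C@@H](c1ccc(OCOC)c(CC=C(C)C)c1OCOC)Cc1ccc(O)c(CC=C(C)C)c1O[Si](C(C)C)(C(C)C)C(C)C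
F8 | step 8 | (1E,3RS,6R)-6-Ar-7-[(5-methylhex-4-en-1-yn-1-yl)oxy]-1-(trimethylsilyl)hept-1-en-3-ol | CC(C)=CCC#COC[C@@H](c1ccc(OCOC)c(CC=C(C)C)c1OCOC)CCC(O)/C=C/[Si](C)(C)C
F9 | step 8 | (1E,6R)-6-Ar-7-[(5-methylhex-4-en-1-yn-1-yl)oxy]-1-(trimethylsilyl)hept-1-en-3-one | CC(C)=CCC#COC[C@@H](c1ccc(OCOC)c(CC=C(C)C)c1OCOC)CCC(=O)/C=C/[Si](C)(C)C
F10 | step 8 | (1E,6R)-6-Ar-4-diazo-7-[(5-methylhex-4-en-1-yn-1-yl)oxy]-1-(trimethylsilyl)hept-1-en-3-one | C[Si](C)(C)/C=C/C(=O)C(=[N+]=[N-])C[C@H](c1ccc(OCOC)c(CC=C(C)C)c1OCOC)COC#CCC=C(C)C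
F11 | step 8 | (3R)-3-Ar-8-(3-methylbut-2-en-1-yl)-6-(trimethylsilyl)-3,4-dihydro-2H-chromen-7-ol | CC(C)=CCc1c(OCOC)ccc([C@@H]2COc3c(cc([Si](C)(C)C)c(O)c3CC=C(C)C)C2)c1OCOC
F12 | step 4 | rac-2-Ar-5,5-dimethoxypentan-1-ol | OCC(c1ccc(OCOC)c(CC=C(C)C)c1OCOC)CCC(OC)OC
F13 | step 4 | rac-2-Ar-5,5-dimethoxypentanal | O=CC(c1ccc(OCOC)c(CC=C(C)C)c1OCOC)CCC(OC)OC
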